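Retrosynthesis: the hydroquinone is traced back to its dimethyl ether, and then a single bond is cut, C6'–C9, between the prenyl-bearing quaternary carbon (alpha to one enedione carbonyl) and the benzylic methine. This bond is an edge of both the five-membered ring and the cyclohexene ring of the benzobicyclo[3.2.1]octadiene, so the one cut opens both and leaves a cyclohexenedione spiro-linked to a benzocycloheptene whose only fixed stereocentre is the aryl- and vinyl-bearing quaternary carbon C5.
Further cuts: prenyl–C6' (enolate alkylation), C5–C6 (dearomative spiro-alkenylation of a 2-arylphenol by a (Z)-iodoalkene), methyl and iodine on the alkene (carboalumination), carbinol–CH2 (propargylation) and the biaryl bond (Suzuki–Miyaura).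
Forward: both six-membered carbocycles are bought as benzene rings and joined; the seven-membered ring forms when one arene is dearomatised to the spiro dienone (the future enedione ring); the transannular bond then divides the seven-membered ring into the five-membered and the cyclohexene ring; the second arene is released as the hydroquinone last.
Stereochemistry: C5 comes from the chiral ligand on palladium (step 7); C9 and C6' come from C5 in step 10 (bicycle geometry and ring-fusion preference); the carbinol carbon and the prenylated CH are carried as mixtures because both become planar in step 10.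

Key step: step 10

Remark: the sense of induction of the chiral ligand in step 7 cannot be fixed on paper; AntPhos is taken in whichever antipode proves to form the spiro centre with the drawn configuration.
Locants (spiro numbering, kept for the bridged compounds): C1–C4 arene carbons, C4a, C5 (spiro carbon), C6 (=CH), C7 (C–CH3), C8 (CH2), C9 (benzylic carbon), C9a; six-membered ring C1' (= C5), C2' (C=O from the phenol carbon), C3'=C4', C5' (the carbon that carried OCH3), C6' (the carbon that receives prenyl).

Step 1
Reactants: 1 2,5-dimethoxybenzaldehyde
Product: 5 2-iodo-3,6-dimethoxybenzaldehyde, via lithium amino alkoxide 2 (not isolated), via ortho-lithiated amino alkoxide 3 (not isolated), via iodinated amino alkoxide 4 (not isolated)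
Conditions: LiN(Me)CH2CH2NMe2 (from the amine and n-BuLi), THF, -20 °C; n-BuLi, -20 °C; I2, THF, -78 °C to rt; H2O
Reagents that add atoms: iodine, [I][I]
Why: Directed ortho-metalation through an alpha-amino alkoxide: the lithium amide adds to the aldehyde and masks it, and its chelating diamine arm together with the 5-methoxy group steers n-BuLi to C6, the one position between the two directing groups; iodine traps the aryllithium and water collapses the hemiaminal back to the aldehyde.

Step 2
Reactants: 5 2-iodo-3,6-dimethoxybenzaldehyde; 6 (2-hydroxy-5-methoxyphenyl)boronic acid
Product: 7 2'-hydroxy-3,5',6-trimethoxybiphenyl-2-carbaldehyde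
Conditions: Pd(OAc)2 (3 mol %), SPhos (6 mol %), K3PO4, toluene/H2O, 80 °C
Reagents that add atoms: none
Why: Suzuki–Miyaura coupling: the electron-rich dialkylbiarylphosphine makes oxidative addition and transmetalation workable for the doubly ortho-substituted iodide, free phenol and aldehyde are tolerated, and the product should rest as its six-membered lactol while reacting as the hydroxy aldehyde.

Step 3
Reactants: 7 2'-hydroxy-3,5',6-trimethoxybiphenyl-2-carbaldehyde; 8 propargyl bromide
Product: 9 1-(2'-hydroxy-3,5',6-trimethoxybiphenyl-2-yl)but-3-yn-1-ol (racemic)
Conditions: Zn dust, THF/sat. aq. NH4Cl, 0 °C to rt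
Reagents that add atoms: none
Why: Zinc Barbier propargylation: allenylzinc bromide made in the flask adds through a cyclic SE2' transition state to the aldehyde that the lactol releases, so the propargyl and not the allenyl carbinol forms; the new carbinol centre is racemic on purpose, because step 10 turns it into a planar cation.

Step 4
Reactants: 9 1-(2'-hydroxy-3,5',6-trimethoxybiphenyl-2-yl)but-3-yn-1-ol; 10 trimethylaluminium
Product: 13 (Z)-4-iodo-3-methyl-1-(2'-hydroxy-3,5',6-trimethoxybiphenyl-2-yl)but-3-en-1-ol (racemic), via E-alkenylalane 11 (not isolated), via cyclic Z-alkenylalane 12 (not isolated)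
Conditions: Me3Al (5 equiv), Cp2ZrCl2 (0.3 equiv), ClCH2CH2Cl, 0 °C to rt, then reflux; I2, THF, -30 to 0 °C; aq. potassium sodium tartrate
Reagents that add atoms: iodine, [I][I]
Why: Negishi zirconium-catalysed carboalumination followed by chelation-driven isomerisation: methyl and aluminium add syn to the terminal alkyne with methyl on the internal carbon, heating lets the alkenylalane invert to the (Z) isomer held in a six-membered ring by the neighbouring aluminium alkoxide, and iodine cleaves the C–Al bond with retention, so iodine ends cis to the carbinol-bearing chain as the later ring closure requires.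

Step 5
Reactants: 13 (Z)-4-iodo-3-methyl-1-(2'-hydroxy-3,5',6-trimethoxybiphenyl-2-yl)but-3-en-1-ol
Product: 14 bis-pivalate of 13 (aryl pivalate and benzylic pivalate)
Conditions: PivCl (3 equiv), Et3N, DMAP, CH2Cl2, 0 °C to reflux
Reagents that add atoms: pivaloyl chloride, CC(C)(C)C(=O)Cl
Why: Nucleophile-catalysed acylation (DMAP, through the N-pivaloylpyridinium ion) esterifies the phenol at once and the shielded benzylic alcohol on warming; the alkenyl iodide and the aryl ethers are inert.

Step 6
Reactants: 14 bis-pivalate of 13
Product: 15 (Z)-1-(2'-hydroxy-3,5',6-trimethoxybiphenyl-2-yl)-4-iodo-3-methylbut-3-en-1-yl pivalate (racemic)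
Conditions: K2CO3 (0.5 equiv), MeOH/THF, 0 °C to rt
Reagents that add atoms: none
Why: Base-catalysed transesterification (methanolysis): the aryl ester, with phenoxide as leaving group, is cleaved much faster than the secondary alkyl pivalate flanked by two ortho substituents, which frees only the phenol needed for the dearomatisation.

Step 7
Reactants: 15 (Z)-1-(2'-hydroxy-3,5',6-trimethoxybiphenyl-2-yl)-4-iodo-3-methylbut-3-en-1-yl pivalate
Product: 16 (S)-1,4,5'-trimethoxy-7-methyl-2'-oxo-8,9-dihydrospiro[benzo[7]annulene-5,1'-cyclohexa[3,5]dien]-9-yl pivalate (both C9 epimers)
Conditions: Pd2(dba)3 (2.5 mol %), AntPhos (6 mol %; ligand enantiomer chosen for the (S) spiro centre of 16), K2CO3, degassed toluene, 80 °C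
Reagents that add atoms: none
Why: Palladium-catalysed intramolecular dearomative C-alkenylation of a phenol (the alkenyl counterpart of the arylative phenol dearomatisation): zerovalent palladium inserts into the C–I bond with retention of the (Z) geometry, the phenoxide binds, and C–C reductive elimination at the aryl-bearing ortho carbon (the only ring carbon the tether reaches without a nine-membered ring) closes the seven-membered ring to a dienone that cannot re-aromatise; the chiral monophosphine selects one face of the phenoxide ring of the freely rotating biaryl in the bond-forming event and so sets C5, and each carbinol epimer is expected to cyclise under catalyst control.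

Step 8
Reactants: 16 spiro methoxy dienone
Product: 17 (R)-1,4-dimethoxy-7-methyl-2',5'-dioxo-8,9-dihydrospiro[benzo[7]annulene-5,1'-cyclohex[3]en]-9-yl pivalate (both C9 epimers)
Conditions: oxalic acid, THF/H2O, 0 °C to rt
Reagents that add atoms: water, O
Why: Acid-catalysed enol ether hydrolysis (protonation at C6', addition of water to the oxocarbenium ion, loss of methanol) unmasks the C5' ketone and creates the single methylene flanked by a carbonyl; pivalate and quaternary C5 are untouched (the descriptor changes only through the priority order), and the dienone is taken into this step without storage because such dienones can dimerise.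

Step 9
Reactants: 17 spiro cyclohexenedione; 18 prenyl bromide
Product: 20 (5S)-1,4-dimethoxy-7-methyl-6'-(3-methylbut-2-en-1-yl)-2',5'-dioxo-8,9-dihydrospiro[benzo[7]annulene-5,1'-cyclohex[3]en]-9-yl pivalate (epimers at C6' and C9), via lithium enolate 19 (not isolated)
Conditions: LiN(SiMe3)2, THF, -78 °C (17 added to the base); then 18, DMPU, -78 to -30 °C
Reagents that add atoms: none
Why: Ketone enolate alkylation (SN2 on an allylic bromide): C6' is the only enolisable position, the lithium enolate forms irreversibly in the cold and the soft prenyl bromide alkylates it on carbon; the new CH centre forms as a mixture, which is harmless because step 10 returns it to an enol ether.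

Step 10
Reactants: 20 prenylated spiro cyclohexenedione
Product: 23 bridged tetracycle as hydroquinone dimethyl ether, 20 with C6' bonded to C9 in place of the pivalate, (6'S,5R,9R), via silyl dienol ether 21 (not isolated), via benzylic cation 22 (not isolated)
Conditions: TMSOTf (1.2 equiv), iPr2NEt (1.5 equiv), CH2Cl2, -78 to 0 °C; then TMSOTf (1.5 equiv), -78 to -40 °C; aq. NaHCO3
Reagents that add atoms: none
Why: Proposed new method: the first charge of TMSOTf with the amine in slight excess converts the ketone next to the prenyl-bearing CH, the one enolisable position because every other alpha-carbon is vinylic or quaternary, into the single silyl dienol ether 21; the second charge, now in excess over the amine, silylates the pivalate carbonyl and ionises C9–O to the benzylic cation 22 that the ortho methoxy group stabilises, C6' then bonds to C9 across the seven-membered ring and the silyloxocarbenium ion hands its silyl group back to triflate, which restores the enedione. The closest known reaction type is the Lewis-acid-promoted SN1 alkylation of silyl enol ethers by benzylic or tertiary esters and halides, which serves to make quaternary carbons and has been run in one pot with TMSOTf and an amine, together with the intramolecular enolate alkylations that close bicyclo[3.2.1]octanes; a transannular version that builds a bridged ring and two adjacent quaternary carbons is not known. Both rings close enol-exo at C6' and, counted from the departing pivalate, exo-tet at C9, the five-membered ring (C5, C4a, C9a, C9, C6') as a 5-(enolexo)-exo-tet and the cyclohexene ring (C5, C6, C7, C8, C9, C6') as a 6-(enolexo)-exo-tet closure; seen from the free cation the five-membered closure is endo to the C9a–C9 pi-bond, which a carbocation tolerates by twisting C9 out of conjugation as the bond forms, as in phthalan-forming cation captures. The configuration at C9 follows from C5 alone, since the one-carbon bridge can span only the face of the seven-membered ring on which C6' is held; at C6' the benzylic carbon, which hangs from C5 through the two arene carbons, can come over the enol carbon only from the side on which the C5–aryl bond stands roughly perpendicular to the enedione ring, and bonding there puts prenyl on the side of the C6=C7 bridge and the C5' carbonyl on the side of the arene (enedione ring cis-fused to the five-membered ring and trans-fused to the cyclohexene ring), whereas the opposite enol face would have to build a strained trans-fused indane. The step needs C- over O-alkylation and substitution over proton loss from the allylic C8 methylene or capture of the cation by the prenyl alkene: the spiro centre ties nucleophile and electrophile into one medium ring so that the five-membered C–C closure costs little entropy, the product has two fully substituted ring-fusion carbons and can neither aromatise nor ionise back, and cold conditions, triflate as counter-ion and the absence of free amine during ionisation hold elimination back.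

Step 11
Reactants: 23 bridged tetracycle as hydroquinone dimethyl ether
Product: 24 bridged tetracycle with the arene oxidised to the 1,4-benzoquinone, spatial arrangement as in 23, descriptors (6'S,5S,9R)
Conditions: (NH4)2Ce(NO3)6 (2.5 equiv), MeCN/H2O, 0 °C
Reagents that add atoms: water, O
Why: Oxidative demethylation of a hydroquinone dimethyl ether by tetravalent cerium (single-electron oxidation of the arene, attack of water, loss of methanol) gives the quinone; in the cold and within minutes the enedione and the two trisubstituted alkenes should not react, and no stereocentre is touched (the C5 descriptor changes only because the quinone ring outranks C6').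

Step 12
Reactants: 24 bridged quinone
Product: 25 target CNP0513322.1, (6'S,5R,9R)
Conditions: Na2S2O4, EtOAc/H2O, rt, brief contact, under argon
Reagents that add atoms: none
Why: Dithionite reduction of a quinone to the hydroquinone: the benzoquinone is a far better electron acceptor than the enedione, so a short biphasic contact should reduce it alone, and work-up under argon avoids re-oxidation; the three stereocentres are not involved.

Compound list
1 | 2,5-dimethoxybenzaldehyde | COc1ccc(OC)c(C=O)c1 | starting material
2 | lithium (2,5-dimethoxyphenyl)[(2-dimethylaminoethyl)(methyl)amino]methanolate (alpha-amino alkoxide) | COc1ccc(OC)c(c1)C(O[Li])N(C)CCN(C)C | intermediate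
3 | 6-lithio derivative of 2 (aryllithium between the carbinol carbon and the 5-methoxy group) | COc1ccc(OC)c(C(O[Li])N(C)CCN(C)C)c1[Li] | intermediate
4 | 6-iodo derivative of 2 | COc1ccc(OC)c(C(O[Li])N(C)CCN(C)C)c1I | intermediate
5 | 2-iodo-3,6-dimethoxybenzaldehyde | COc1ccc(OC)c(C=O)c1I | intermediate
6 | (2-hydroxy-5-methoxyphenyl)boronic acid | COc1ccc(O)c(B(O)O)c1 | starting material
7 | 2'-hydroxy-3,5',6-trimethoxybiphenyl-2-carbaldehyde (open form; rests as the lactol 2,7,10-trimethoxy-6H-benzo[c]chromen-6-ol) | COc1ccc(O)c(c1)-c1c(OC)ccc(OC)c1C=O | intermediate
8 | propargyl bromide (3-bromoprop-1-yne) | C#CCBr | starting material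
9 | 1-(2'-hydroxy-3,5',6-trimethoxybiphenyl-2-yl)but-3-yn-1-ol, racemic | COc1ccc(O)c(c1)-c1c(OC)ccc(OC)c1C(O)CC#C | intermediate
10 | trimethylaluminium | C[Al](C)C | starting material
11 | (E)-alkenylalane from syn-carboalumination of 9, phenol and carbinol as dimethylaluminium oxides, aluminium trans to the chain | COc1ccc(O[Al](C)C)c(c1)-c1c(OC)ccc(OC)c1C(O[Al](C)C)C/C(C)=C/[Al](C)C | intermediate
12 | cyclic (Z)-alkenylalane, six-membered ring of carbinol carbon, CH2, C(CH3)=CH, Al(CH3) and O | COc1ccc(O[Al](C)C)c(c1)-c1c(OC)ccc(OC)c1C1C/C(C)=C\[Al](C)O1 | intermediate
13 | (Z)-4-iodo-3-methyl-1-(2'-hydroxy-3,5',6-trimethoxybiphenyl-2-yl)but-3-en-1-ol, racemic, iodine cis to the CH2 chain | COc1ccc(O)c(c1)-c1c(OC)ccc(OC)c1C(O)C/C(C)=C\I | intermediate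
14 | bis-pivalate of 13 (aryl and benzylic esters) | COc1ccc(OC(=O)C(C)(C)C)c(c1)-c1c(OC)ccc(OC)c1C(OC(=O)C(C)(C)C)C/C(C)=C\I | intermediate
15 | (Z)-1-(2'-hydroxy-3,5',6-trimethoxybiphenyl-2-yl)-4-iodo-3-methylbut-3-en-1-yl pivalate, racemic | COc1ccc(O)c(c1)-c1c(OC)ccc(OC)c1C(OC(=O)C(C)(C)C)C/C(C)=C\I | intermediate
16 | (S)-1,4,5'-trimethoxy-7-methyl-2'-oxo-8,9-dihydrospiro[benzo[7]annulene-5,1'-cyclohexa[3,5]dien]-9-yl pivalate, both C9 epimers | C1=C(OC)C=CC(=O)[C@@]12C=C(C)CC(OC(=O)C(C)(C)C)c3c(OC)ccc(OC)c32 | intermediate
17 | (R)-1,4-dimethoxy-7-methyl-2',5'-dioxo-8,9-dihydrospiro[benzo[7]annulene-5,1'-cyclohex[3]en]-9-yl pivalate, both C9 epimers | C1C(=O)C=CC(=O)[C@@]12C=C(C)CC(OC(=O)C(C)(C)C)c3c(OC)ccc(OC)c32 | intermediate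
18 | prenyl bromide (1-bromo-3-methylbut-2-ene) | CC(C)=CCBr | starting material
19 | lithium enolate of 17 (O–Li on C5', C5'=C6'), spiro centre S | C1=C(O[Li])C=CC(=O)[C@@]12C=C(C)CC(OC(=O)C(C)(C)C)c3c(OC)ccc(OC)c32 | intermediate
20 | (5S)-1,4-dimethoxy-7-methyl-6'-(3-methylbut-2-en-1-yl)-2',5'-dioxo-8,9-dihydrospiro[benzo[7]annulene-5,1'-cyclohex[3]en]-9-yl pivalate, epimers at C6' and C9 | CC(C)=CCC1C(=O)C=CC(=O)[C@@]12C=C(C)CC(OC(=O)C(C)(C)C)c3c(OC)ccc(OC)c32 | intermediate
21 | trimethylsilyl dienol ether of 20 (O–SiMe3 on C5', C5'=C6'), spiro centre S | CC(C)=CCC1=C(O[Si](C)(C)C)C=CC(=O)[C@@]12C=C(C)CC(OC(=O)C(C)(C)C)c3c(OC)ccc(OC)c32 | intermediate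
22 | benzylic cation at C9 derived from 21, triflate ion pair | CC(C)=CCC1=C(O[Si](C)(C)C)C=CC(=O)[C@@]12C=C(C)C[CH+]c3c(OC)ccc(OC)c32.[O-]S(=O)(=O)C(F)(F)F | intermediate
23 | bridged tetracycle as hydroquinone dimethyl ether: enedione ring fused along C5–C6' to a 1,4-dimethoxybenzo-fused bicyclo[3.2.1]octadiene, prenyl on C6', (6'S,5R,9R) | CC(C)=CC[C@@]12C(=O)C=CC(=O)[C@@]13C=C(C)C[C@@H]2c1c(OC)ccc(OC)c13 | intermediate
24 | bridged tetracycle with the arene as 1,4-benzoquinone, same spatial arrangement as 23, (6'S,5S,9R) | CC(C)=CC[C@@]12C(=O)C=CC(=O)[C@@]13C=C(C)C[C@@H]2C1=C3C(=O)C=CC1=O | intermediate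
25 | CNP0513322.1, bridged tetracycle with free hydroquinone, (6'S,5R,9R) | CC(C)=CC[C@@]12C(=O)C=CC(=O)[C@@]13C=C(C)C[C@@H]2c1c(O)ccc(O)c13 | target

Total step count: 12. Longest linear sequence: 12 steps (1 to 25).

Steps most likely to fail

Step 10 (carries the label). After ionisation, loss of a proton from the allylic C8 methylene (to a conjugated benzocycloheptatriene) or capture of the cation by the prenyl alkene may outpace the transannular C–C bond formation, or the hindered C6'–H may resist silylation. The fallback uses known chemistry, sets out from 20 and returns at 23. The pivalate is exchanged for bromide with TMSBr (CH2Cl2, -20 °C, 2,6-di-tert-butylpyridine as proton scavenger) to give the benzylic bromide F1, used crude. The ring is then closed under basic conditions by intramolecular ketone enolate alkylation, the established way of closing bicyclo[3.2.1]octanes: KN(SiMe3)2 (1.05 equiv), THF, -78 to 0 °C, forms the potassium enolate at C6', which displaces bromide across the ring and gives 23. A little Bu4NBr lets the two bromide epimers interconvert so that both pass through the one with backside access; the ring-fusion argument for C6' is unchanged.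

Step 7. C–C reductive elimination from the eight-membered palladacycle may be too slow, so that protodeiodination or displacement of the benzylic ester by the phenoxide oxygen (closing a benzo[c]chromene) takes over; the mismatched half of the racemic carbinol may also erode catalyst control. The fallback sets out from 15 and returns at 17. The phenol is oxidised with PhI(OAc)2 in MeOH at 0 °C to the quinone monoketal F2, which has no phenoxide and presents the aryl-bearing ring carbon as an alkene carbon. An asymmetric intramolecular Heck cyclisation (Pd2(dba)3, BINAP of the matching antipode, HCO2Na, DMF, 80 °C) then adds the alkenylpalladium 7-exo to that carbon, the mode by which Heck cyclisations build quaternary stereocentres. The resulting alkylpalladium has no beta-hydrogen and is reduced by formate to the spiro ketal enone F3; any part that instead expels beta-methoxide is 16 itself. The aqueous acid of step 8 hydrolyses the ketal of F3 and gives 17.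

Step 9. The delocalised enolate may be alkylated on oxygen or add in Michael fashion to enedione not yet deprotonated, and C-alkylation next to the quaternary spiro carbon may be slow. The fallback sets out from 17 and returns at 20. Soft enolisation without a free enolate (TBSOTf, Et3N, CH2Cl2, -78 to 0 °C) gives the tert-butyldimethylsilyl dienol ether F4. It is prenylated under neutral conditions by the palladium-catalysed Tsuji allylation of silyl enol ethers with an allylic carbonate (3-methylbut-2-enyl methyl carbonate, Pd2(dba)3, dppe, THF, 60 °C): the pi-prenyl complex of divalent palladium is attacked at its unsubstituted terminus by the enolate released when methoxide removes the silyl group, which gives 20.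

Further compounds
F1 | step 10 | (5S)-9-bromo-1,4-dimethoxy-7-methyl-6'-(3-methylbut-2-en-1-yl)-8,9-dihydrospiro[benzo[7]annulene-5,1'-cyclohex[3]ene]-2',5'-dione, epimers at C6' and C9 | CC(C)=CCC1C(=O)C=CC(=O)[C@@]12C=C(C)CC(Br)c3c(OC)ccc(OC)c32
F2 | step 7 | quinone monoketal of 15: 4,4-dimethoxycyclohexa-2,5-dien-1-one carrying at C2 the 3,6-dimethoxyphenyl ring with its (Z)-4-iodo-3-methyl-1-(pivaloyloxy)but-3-enyl chain, racemic | COC1(OC)C=CC(=O)C(=C1)c1c(OC)ccc(OC)c1C(OC(=O)C(C)(C)C)C/C(C)=C\I
F3 | step 7 | (R)-1,4,5',5'-tetramethoxy-7-methyl-2'-oxo-8,9-dihydrospiro[benzo[7]annulene-5,1'-cyclohex[3]en]-9-yl pivalate, both C9 epimers | C1C(OC)(OC)C=CC(=O)[C@@]12C=C(C)CC(OC(=O)C(C)(C)C)c3c(OC)ccc(OC)c32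
F4 | step 9 | tert-butyldimethylsilyl dienol ether of 17 (O–Si on C5', C5'=C6'), spiro centre S | C1=C(O[Si](C)(C)C(C)(C)C)C=CC(=O)[C@@]12C=C(C)CC(OC(=O)C(C)(C)C)c3c(OC)ccc(OC)c32
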